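**Retrosynthetic overview** (clerodane numbering: ring A = C1–C5 and C10; ring B = C5–C10; C17 on C8, C18 on C4, C19 on C5, C20 on C9; side chain C11–C16)

1. Target ⇐ acylation and desilylation of 33 ⇐ Suzuki–Miyaura union (C12–C13) of alkylboronate 28 with (Z)-vinyl iodide 32, which carries the side-chain alkene geometry.
2. C9–C11 and the quaternary C9 ⇐ Giese addition of the tertiary C9 radical (from trans-decalone 23 via MeLi and an oxalate) to a vinylboronate, on the face opposite the axial C19.
3. Decalone 23 ⇐ isoxazoline 18 by N–O cleavage, dehydration, enone reduction and base equilibration of C8 and C10.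
4. Key disconnection: ring B by a formal [4+2] of the C7–C6–C5–C10 unit of ring A diene 10 with (E)-1-nitropropene as a methylketene equivalent, forming C7–C8 (conjugate addition) and C9–C10 (intramolecular silyl nitronate cycloaddition). Ring A comes first (Birch reduction–alkylation of an arene, sets C5), ring B second.
5. Enabling feature: C9 lies between C8 and C10 in ring B. With C9 as a ketone both neighbours are epimerizable and the trans ring fusion with equatorial C17 is the thermodynamic form, so the annulation needs no stereocontrol. The C18 methyl on C4 blocks C3=C4, so only C1=C10 reacts.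

Key step: step 7

Assumption: the facial sense of the alkylation in step 2 is taken to be that of 2-alkylbenzamides of this auxiliary; if it is the opposite, the (S)-auxiliary is used and nothing else changes.

**Route**

Step 1
Reactants: 1 2-methylbenzoyl chloride; 2 (R)-2-(methoxymethyl)pyrrolidine
Product: 3 [(2R)-2-(methoxymethyl)pyrrolidin-1-yl](2-methylphenyl)methanone
Conditions: Et3N, CH2Cl2, 0 → 25 °C
Reagents that add atoms: none
Why: N-acylation of the secondary amine by the acid chloride (Schotten–Baumann-type amide formation) attaches the chiral controller for the Birch step.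

Step 2
Reactants: 3 [(2R)-2-(methoxymethyl)pyrrolidin-1-yl](2-methylphenyl)methanone
Product: 5 [(2R)-2-(methoxymethyl)pyrrolidin-1-yl][(1R)-1,2-dimethylcyclohexa-2,5-dien-1-yl]methanone, via potassium amide dienolate 4 (not isolated)
Conditions: K, NH3/THF, t-BuOH (1 equiv), −78 °C; then MeI, −78 °C
Reagents that add atoms: iodomethane, CI
Why: Birch reduction–alkylation: two-electron reduction gives the chelated amide dienolate, and C-methylation at the carboxamide-bearing carbon on the face away from the methoxymethyl arm should set the quaternary C5 (auxiliary control) and leave the 1,4-diene of ring A with C18 already on C3=C4.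

Step 3
Reactants: 5 [(2R)-2-(methoxymethyl)pyrrolidin-1-yl][(1R)-1,2-dimethylcyclohexa-2,5-dien-1-yl]methanone
Product: 7 (1R)-1,2-dimethylcyclohexa-2,5-diene-1-carbaldehyde, via zirconated hemiaminal 6 (not isolated)
Conditions: Cp2Zr(H)Cl, THF, 25 °C; then H2O
Reagents that add atoms: none
Why: hydrozirconation of the tertiary amide carbonyl (amide-to-aldehyde reduction) stops at the O-zirconated hemiaminal, which on work-up should give the non-enolizable aldehyde and release the auxiliary, the internal ring alkenes reacting far more slowly.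

Step 4
Reactants: 7 (1R)-1,2-dimethylcyclohexa-2,5-diene-1-carbaldehyde
Product: 8 (6R)-6-ethenyl-1,6-dimethylcyclohexa-1,4-diene
Conditions: Ph3PCH3Br, KOtBu, THF, 0 → 25 °C
Reagents that add atoms: methyltriphenylphosphonium bromide, C[P+](c1ccccc1)(c1ccccc1)c1ccccc1.[Br-]
Why: Wittig methylenation of the hindered but non-enolizable aldehyde brings in C7 as the terminal carbon of a vinyl group.

Step 5
Reactants: 8 (6R)-6-ethenyl-1,6-dimethylcyclohexa-1,4-diene
Product: 10 (6R)-6-(2-iodoethyl)-1,6-dimethylcyclohexa-1,4-diene, via alkylzirconocene chloride 9 (not isolated)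
Conditions: Cp2Zr(H)Cl, THF, 25 °C; then I2, 0 °C
Reagents that add atoms: iodine, II
Why: hydrozirconation puts zirconium on the terminal carbon of the only monosubstituted alkene (anti-Markovnikov, ring alkenes untouched) and iodinolysis of the C–Zr bond should give the primary iodide.

Step 6
Reactants: 11 1-nitropropan-2-ol
Product: 13 (E)-1-nitroprop-1-ene, via nitro mesylate 12 (not isolated)
Conditions: MsCl, Et3N, CH2Cl2, −10 → 25 °C
Reagents that add atoms: none
Why: mesylation and E1cB elimination of the β-nitro alcohol should give the conjugated nitroalkene as its more stable (E)-isomer.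

Step 7
Reactants: 10 (6R)-6-(2-iodoethyl)-1,6-dimethylcyclohexa-1,4-diene; 13 (E)-1-nitroprop-1-ene
Product: 18 tricyclic 2-isoxazoline (C9=N–O–C1; ring B cis-fused to ring A; both C8 epimers), via Grignard reagent 14 (not isolated), via iodomagnesium nitronate 15 (not isolated), via trimethylsilyl nitronate 16 (not isolated), via N-silyloxyisoxazolidine 17 (not isolated)
Conditions: Mg, THF, 25 °C; then 13, CuBr·SMe2 (5 mol %), −78 °C; TMSCl, −78 → 60 °C; then TsOH·H2O (cat.), 25 °C
Reagents that add atoms: none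
Why: Copper-catalysed conjugate addition of Grignard reagent 14 to the β-carbon of nitroalkene 13 forms C7–C8 and a metal nitronate, O-silylation turns this into silyl nitronate 16, which adds as a 1,3-dipole across C1=C10 to form C9–C10 and O–C1, and acid-induced loss of Me3SiOH gives the isoxazoline. The closest known reaction type is the tandem Michael addition/intramolecular silyl nitronate–olefin cycloaddition, here with nitropropene acting as a methylketene equivalent. Ring B closes as a six-membered carbocycle by a concerted suprafacial [3+2] addition in the fused mode (dipole carbon to the proximal alkene carbon C10), and the isoxazolidine ring closes in the same event. C10 and C1 are set cis to the C6 tether by the intramolecular delivery and C8 forms without control. None of these centres has to be controlled, because C9 becomes a ketone (C8 and C10 then epimerizable) and the C1 oxygen is removed. The step needs site selectivity for C1=C10 over C3=C4, secured by the C18 methyl (bond formation at the fully substituted C4 next to quaternary C5 is disfavoured), and 1,4- over 1,2-addition to the nitroalkene, secured by copper catalysis at low temperature.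

Step 8
Reactants: 18 tricyclic 2-isoxazoline
Product: 19 (4aR)-8-hydroxy-2,4a,5-trimethyl-3,4,4a,7,8,8a-hexahydronaphthalen-1(2H)-one (cis-fused; both C2 epimers)
Conditions: H2 (1 atm), Raney Ni, B(OH)3, MeOH/H2O (5:1), 25 °C
Reagents that add atoms: water, O
Why: hydrogenolysis of the N–O bond and hydrolysis of the resulting β-hydroxy imine in the boric acid buffer unmask the C9 ketone, and the hindered trisubstituted C3=C4 alkene should survive.

Step 9
Reactants: 19 (4aR)-8-hydroxy-2,4a,5-trimethyl-3,4,4a,7,8,8a-hexahydronaphthalen-1(2H)-one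
Product: 20 (4aS)-2,4a,5-trimethyl-3,4,4a,7-tetrahydronaphthalen-1(2H)-one (both C2 epimers)
Conditions: TsOH·H2O (cat.), PhMe, 80 °C
Reagents that add atoms: none
Why: acid-catalysed β-elimination of water from the β-hydroxy ketone should give the conjugated enone (C10=C1), the more stable regioisomer, and so removes the C1 oxygen.

Step 10
Reactants: 20 (4aS)-2,4a,5-trimethyl-3,4,4a,7-tetrahydronaphthalen-1(2H)-one
Product: 23 (2R,4aR,8aS)-2,4a,5-trimethyl-3,4,4a,7,8,8a-hexahydronaphthalen-1(2H)-one, via lithium enolate 21 (not isolated), via ketone epimer mixture 22 (not isolated)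
Conditions: Li, NH3/THF, t-BuOH (1 equiv), −78 °C; NH4Cl; then NaOMe (cat.), MeOH, 25 °C
Reagents that add atoms: none
Why: dissolving-metal reduction of the enone gives the C9 enolate, and protonation followed by methoxide equilibration of both α-centres should funnel all isomers to the trans-fused decalone with equatorial C17 (thermodynamic control: the axial C19 is 1,3 to the trigonal C9 and a 2-methylcyclohexanone prefers the equatorial methyl), while the isolated C3=C4 alkene is inert.

Step 11
Reactants: 23 (2R,4aR,8aS)-2,4a,5-trimethyl-3,4,4a,7,8,8a-hexahydronaphthalen-1(2H)-one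
Product: 24 (2R,4aR,8aS)-1,2,4a,5-tetramethyl-1,2,3,4,4a,7,8,8a-octahydronaphthalen-1-ol (either C1 epimer)
Conditions: MeLi, CeCl3, THF, −78 °C
Reagents that add atoms: methyllithium, [Li]C
Why: 1,2-addition of the weakly basic organocerium reagent to the hindered enolizable ketone brings in C20, and the C9 configuration of the carbinol is irrelevant because C9 becomes a radical.

Step 12
Reactants: 24 (2R,4aR,8aS)-1,2,4a,5-tetramethyl-1,2,3,4,4a,7,8,8a-octahydronaphthalen-1-ol
Product: 26 cesium oxalate of alcohol 24, via methyl oxalate 25 (not isolated)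
Conditions: ClC(O)CO2Me, Et3N, DMAP (cat.), CH2Cl2, 0 °C; then CsOH (1 equiv), THF/H2O, 25 °C
Reagents that add atoms: methyl chlorooxoacetate, COC(=O)C(Cl)=O; CsOH, [Cs+].[OH-]
Why: acylation of the tertiary alcohol by the reactive oxalyl chloride half-ester and selective saponification of the methyl ester should give the stable cesium oxalate, a precursor of the tertiary radical.

Step 13
Reactants: 26 cesium oxalate of alcohol 24; 27 2-ethenyl-4,4,5,5-tetramethyl-1,3,2-dioxaborolane
Product: 28 4,4,5,5-tetramethyl-2-{2-[(1S,2R,4aR,8aR)-1,2,4a,5-tetramethyl-1,2,3,4,4a,7,8,8a-octahydronaphthalen-1-yl]ethyl}-1,3,2-dioxaborolane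
Conditions: Ir[dF(CF3)ppy]2(dtbbpy)PF6 (1 mol %), DME/DMF (3:1), H2O (10 equiv), blue LEDs, 60 °C
Reagents that add atoms: none
Why: photoredox oxidation of the oxalate triggers double decarboxylation to the tertiary C9 radical, which undergoes Giese addition to the vinylboronate followed by reduction and protonation of the α-boryl radical; the C9–C11 bond should form on the equatorial face anti to the axial C19, so that C20 ends axial and cis to C19 (substrate control).

Step 14
Reactants: 29 but-2-yne-1,4-diol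
Product: 30 4-{[tert-butyl(dimethyl)silyl]oxy}but-2-yn-1-ol
Conditions: NaH (1 equiv), TBSCl (1 equiv), THF, 0 → 25 °C
Reagents that add atoms: tert-butyldimethylsilyl chloride, CC(C)(C)[Si](C)(C)Cl
Why: monosilylation of the symmetrical diol through its mono-sodium alkoxide differentiates the two hydroxyls of the later C15 and C16.

Step 15
Reactants: 30 4-{[tert-butyl(dimethyl)silyl]oxy}but-2-yn-1-ol
Product: 32 (2Z)-4-{[tert-butyl(dimethyl)silyl]oxy}-3-iodobut-2-en-1-ol, via cyclic alkenylaluminate 31 (not isolated)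
Conditions: NaAlH2(OCH2CH2OMe)2, THF, 0 °C; then I2, −78 → 0 °C
Reagents that add atoms: iodine, II
Why: hydroxyl-directed trans-hydroalumination (hydride to the carbon next to the free CH2OH, aluminium to the distal carbon in a five-membered aluminate) and iodinolysis with retention should give the (Z)-vinyl iodide and so fix the side-chain alkene geometry.

Step 16
Reactants: 28 alkylboronate; 32 (2Z)-4-{[tert-butyl(dimethyl)silyl]oxy}-3-iodobut-2-en-1-ol
Product: 33 (2E)-3-({[tert-butyl(dimethyl)silyl]oxy}methyl)-5-[(1S,2R,4aR,8aR)-1,2,4a,5-tetramethyl-1,2,3,4,4a,7,8,8a-octahydronaphthalen-1-yl]pent-2-en-1-ol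
Conditions: Pd(OAc)2 (5 mol %), RuPhos, K3PO4, PhMe/H2O (10:1), 80 °C
Reagents that add atoms: none
Why: B-alkyl Suzuki–Miyaura coupling of the primary alkylboronate with the vinyl iodide forms C12–C13 with retention of alkene geometry and tolerates the free allylic alcohol.

Step 17
Reactants: 33 allylic alcohol; 34 docosanoyl chloride
Product: 35 (2E)-3-({[tert-butyl(dimethyl)silyl]oxy}methyl)-5-[(1S,2R,4aR,8aR)-1,2,4a,5-tetramethyl-1,2,3,4,4a,7,8,8a-octahydronaphthalen-1-yl]pent-2-en-1-yl docosanoate
Conditions: pyridine, DMAP (cat.), CH2Cl2, 0 → 25 °C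
Reagents that add atoms: none
Why: acylation of the only free hydroxyl (primary allylic, C15) by the acid chloride.

Step 18
Reactants: 35 silyl ether ester
Product: 36 (2E)-3-(hydroxymethyl)-5-[(1S,2R,4aR,8aR)-1,2,4a,5-tetramethyl-1,2,3,4,4a,7,8,8a-octahydronaphthalen-1-yl]pent-2-en-1-yl docosanoate
Conditions: HF·pyridine, THF/pyridine, 0 → 25 °C
Reagents that add atoms: none
Why: fluoride-mediated cleavage of the primary silyl ether under buffered conditions frees C16–OH, and the trans arrangement of the two CH2O groups across the double bond should prevent acyl migration.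

**Compound list**

1 | 2-methylbenzoyl chloride | Cc1ccccc1C(Cl)=O | starting material
2 | (R)-2-(methoxymethyl)pyrrolidine | COC[C@H]1CCCN1 | starting material
3 | [(2R)-2-(methoxymethyl)pyrrolidin-1-yl](2-methylphenyl)methanone | COC[C@H]1CCCN1C(=O)c1ccccc1C | intermediate
4 | potassium [(2R)-2-(methoxymethyl)pyrrolidin-1-yl](2-methylcyclohexa-2,5-dien-1-ylidene)methanolate (amide dienolate) | COC[C@H]1CCCN1C([O-])=C1C(C)=CCC=C1.[K+] | intermediate
5 | [(2R)-2-(methoxymethyl)pyrrolidin-1-yl][(1R)-1,2-dimethylcyclohexa-2,5-dien-1-yl]methanone | COC[C@H]1CCCN1C(=O)[C@@]1(C)C(C)=CCC=C1 | intermediate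
6 | chlorido{[(1R)-1,2-dimethylcyclohexa-2,5-dien-1-yl][(2R)-2-(methoxymethyl)pyrrolidin-1-yl]methoxy}bis(cyclopentadienyl)zirconium (zirconated hemiaminal, both epimers at the hemiaminal carbon) | COC[C@H]1CCCN1C(O[Zr](Cl)(C2C=CC=C2)C2C=CC=C2)[C@@]1(C)C(C)=CCC=C1 | intermediate
7 | (1R)-1,2-dimethylcyclohexa-2,5-diene-1-carbaldehyde | O=C[C@@]1(C)C(C)=CCC=C1 | intermediate
8 | (6R)-6-ethenyl-1,6-dimethylcyclohexa-1,4-diene | C=C[C@@]1(C)C(C)=CCC=C1 | intermediate
9 | chlorido{2-[(1R)-1,2-dimethylcyclohexa-2,5-dien-1-yl]ethyl}bis(cyclopentadienyl)zirconium | Cl[Zr](CC[C@@]1(C)C(C)=CCC=C1)(C1C=CC=C1)C1C=CC=C1 | intermediate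
10 | (6R)-6-(2-iodoethyl)-1,6-dimethylcyclohexa-1,4-diene | ICC[C@@]1(C)C(C)=CCC=C1 | intermediate
11 | 1-nitropropan-2-ol (racemic) | CC(O)C[N+](=O)[O-] | starting material
12 | 1-nitropropan-2-yl methanesulfonate | CC(OS(C)(=O)=O)C[N+](=O)[O-] | intermediate
13 | (E)-1-nitroprop-1-ene | C/C=C/[N+](=O)[O-] | intermediate
14 | {2-[(1R)-1,2-dimethylcyclohexa-2,5-dien-1-yl]ethyl}magnesium iodide | I[Mg]CC[C@@]1(C)C(C)=CCC=C1 | intermediate
15 | iodomagnesium nitronate of 4-[(1R)-1,2-dimethylcyclohexa-2,5-dien-1-yl]-2-methyl-1-nitrobutane (both C2 epimers) | CC(CC[C@@]1(C)C(C)=CCC=C1)C=[N+]([O-])O[Mg]I | intermediate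
16 | trimethylsilyl nitronate of the same nitroalkane (both C2 epimers) | CC(CC[C@@]1(C)C(C)=CCC=C1)C=[N+]([O-])O[Si](C)(C)C | intermediate
17 | N-(trimethylsilyloxy)isoxazolidine cycloadduct (ring B cis-fused to ring A; O on C1 syn to the C9–C10 bond; both C8 epimers) | CC1CC[C@@]2(C)C(C)=CC[C@H]3ON(O[Si](C)(C)C)C1[C@@H]23 | intermediate
18 | tricyclic 2-isoxazoline (C9=N–O–C1; ring B cis-fused to ring A; both C8 epimers) | CC1CC[C@@]2(C)C(C)=CC[C@H]3ON=C1[C@@H]23 | intermediate
19 | (4aR)-8-hydroxy-2,4a,5-trimethyl-3,4,4a,7,8,8a-hexahydronaphthalen-1(2H)-one (cis-fused; OH syn to the C1–C8a bond; both C2 epimers) | O=C1C(C)CC[C@@]2(C)C(C)=CC[C@@H](O)[C@@H]12 | intermediate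
20 | (4aS)-2,4a,5-trimethyl-3,4,4a,7-tetrahydronaphthalen-1(2H)-one (both C2 epimers) | O=C1C(C)CC[C@@]2(C)C(C)=CCC=C12 | intermediate
21 | lithium enolate of ketone 22 (O–Li on C9; C9=C10) | [Li]OC1=C2CCC=C(C)[C@]2(C)CCC1C | intermediate
22 | (4aR)-2,4a,5-trimethyl-3,4,4a,7,8,8a-hexahydronaphthalen-1(2H)-one (mixture of C2 and C8a epimers) | O=C1C(C)CC[C@@]2(C)C(C)=CCCC12 | intermediate
23 | (2R,4aR,8aS)-2,4a,5-trimethyl-3,4,4a,7,8,8a-hexahydronaphthalen-1(2H)-one (trans-fused; equatorial 2-methyl) | O=C1[C@H](C)CC[C@@]2(C)C(C)=CCC[C@H]12 | intermediate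
24 | (2R,4aR,8aS)-1,2,4a,5-tetramethyl-1,2,3,4,4a,7,8,8a-octahydronaphthalen-1-ol (either C1 epimer) | CC1(O)[C@H](C)CC[C@@]2(C)C(C)=CCC[C@H]12 | intermediate
25 | methyl (2R,4aR,8aS)-1,2,4a,5-tetramethyl-1,2,3,4,4a,7,8,8a-octahydronaphthalen-1-yl oxalate | COC(=O)C(=O)OC1(C)[C@H](C)CC[C@@]2(C)C(C)=CCC[C@H]12 | intermediate
26 | cesium 2-oxo-2-{[(2R,4aR,8aS)-1,2,4a,5-tetramethyl-1,2,3,4,4a,7,8,8a-octahydronaphthalen-1-yl]oxy}acetate | [Cs+].[O-]C(=O)C(=O)OC1(C)[C@H](C)CC[C@@]2(C)C(C)=CCC[C@H]12 | intermediate
27 | 2-ethenyl-4,4,5,5-tetramethyl-1,3,2-dioxaborolane | C=CB1OC(C)(C)C(C)(C)O1 | starting material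
28 | 4,4,5,5-tetramethyl-2-{2-[(1S,2R,4aR,8aR)-1,2,4a,5-tetramethyl-1,2,3,4,4a,7,8,8a-octahydronaphthalen-1-yl]ethyl}-1,3,2-dioxaborolane | CC1(C)OB(CC[C@@]2(C)[C@H](C)CC[C@@]3(C)C(C)=CCC[C@H]23)OC1(C)C | intermediate
29 | but-2-yne-1,4-diol | OCC#CCO | starting material
30 | 4-{[tert-butyl(dimethyl)silyl]oxy}but-2-yn-1-ol | OCC#CCO[Si](C)(C)C(C)(C)C | intermediate
31 | sodium cyclic alkenylaluminate (five-membered O–Al–C=C–C ring; Al on the carbon that bears CH2OTBS) | [Na+].COCCO[Al-]1(OCCOC)OCC=C1CO[Si](C)(C)C(C)(C)C | intermediate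
32 | (2Z)-4-{[tert-butyl(dimethyl)silyl]oxy}-3-iodobut-2-en-1-ol | OC/C=C(/CO[Si](C)(C)C(C)(C)C)I | intermediate
33 | (2E)-3-({[tert-butyl(dimethyl)silyl]oxy}methyl)-5-[(1S,2R,4aR,8aR)-1,2,4a,5-tetramethyl-1,2,3,4,4a,7,8,8a-octahydronaphthalen-1-yl]pent-2-en-1-ol | OC/C=C(/CO[Si](C)(C)C(C)(C)C)CC[C@@]1(C)[C@H](C)CC[C@@]2(C)C(C)=CCC[C@H]12 | intermediate
34 | docosanoyl chloride | CCCCCCCCCCCCCCCCCCCCCC(Cl)=O | starting material
35 | (2E)-3-({[tert-butyl(dimethyl)silyl]oxy}methyl)-5-[(1S,2R,4aR,8aR)-1,2,4a,5-tetramethyl-1,2,3,4,4a,7,8,8a-octahydronaphthalen-1-yl]pent-2-en-1-yl docosanoate | CCCCCCCCCCCCCCCCCCCCCC(=O)OC/C=C(/CO[Si](C)(C)C(C)(C)C)CC[C@@]1(C)[C@H](C)CC[C@@]2(C)C(C)=CCC[C@H]12 | intermediate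
36 | (2E)-3-(hydroxymethyl)-5-[(1S,2R,4aR,8aR)-1,2,4a,5-tetramethyl-1,2,3,4,4a,7,8,8a-octahydronaphthalen-1-yl]pent-2-en-1-yl docosanoate (CNP0279526.1) | CCCCCCCCCCCCCCCCCCCCCC(=O)OC/C=C(/CO)CC[C@@]1(C)[C@H](C)CC[C@@]2(C)C(C)=CCC[C@H]12 | target

**Step count**

Total: 18 steps. Longest linear sequence: 15 steps (steps 1–5, 7–13 and 16–18).

**Steps most likely to fail**

Step 7. The Grignard reagent may attack the nitro group directly or transfer an electron, and the nitroalkene may oligomerize before conjugate addition. The dipolar ring closure onto the ring alkene next to the quaternary C5 may also be slow enough for the silyl nitronate to decompose. The fallback sets out from iodide 10 and builds the same ketone through an acyl radical. Iodide 10 would alkylate the lithium enolate of ethyl propanoate (LDA, THF/DMPU, −78 °C) to give ethyl 4-[(1R)-1,2-dimethylcyclohexa-2,5-dien-1-yl]-2-methylbutanoate F1, which forms C7–C8. Saponification (LiOH, THF/H2O) would give the acid F2, and PhSeSePh/Bu3P the Se-phenyl selenoester F3. Bu3SnH/AIBN (slow addition, PhH, 80 °C) would generate the acyl radical, whose 6-exo cyclization onto C10 forms C9–C10 and gives ketone mixture 22. Methoxide equilibration would bring this back to the route at 23.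

Step 13. Capture of the hindered tertiary radical by the only weakly electrophilic vinylboronate may be slow, so that the radical is reduced to the hydrocarbon or the oxalate is lost by hydrolysis. The fallback sets out from cesium oxalate 26 and uses methyl acrylate as the acceptor under the same photoredox conditions, giving methyl ester F4 with the same facial selectivity. Saponification would give acid F5, and N-hydroxyphthalimide with a carbodiimide the redox-active ester F6. Nickel-catalysed decarboxylative borylation (B2pin2 activated by MeLi, NiCl2·6H2O, a bipyridine ligand, MgBr2·OEt2, THF/DMF) would remove the extra carbon and return to the route at 28.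

Step 16. Transmetalation of the primary alkyl pinacol boronate may be slow, leaving time for protodeboronation, β-hydride elimination and decay of the vinyl iodide. The fallback sets out from 28 and changes the nucleophile to zinc. Oxidation (NaBO3·4H2O, THF/H2O) would give primary alcohol F7, and I2/PPh3/imidazole the iodide F8. Zinc insertion (Zn, LiCl, THF) would give alkylzinc iodide F9, and Negishi coupling with 32 (Pd(OAc)2, SPhos, slow addition of the zinc reagent) would return to the route at 33.

**Further compounds**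

F1 | step 7 | ethyl 4-[(1R)-1,2-dimethylcyclohexa-2,5-dien-1-yl]-2-methylbutanoate (both C2 epimers) | CCOC(=O)C(C)CC[C@@]1(C)C(C)=CCC=C1
F2 | step 7 | 4-[(1R)-1,2-dimethylcyclohexa-2,5-dien-1-yl]-2-methylbutanoic acid (both C2 epimers) | OC(=O)C(C)CC[C@@]1(C)C(C)=CCC=C1
F3 | step 7 | Se-phenyl 4-[(1R)-1,2-dimethylcyclohexa-2,5-dien-1-yl]-2-methylbutaneselenoate (both C2 epimers) | O=C([Se]c1ccccc1)C(C)CC[C@@]1(C)C(C)=CCC=C1
F4 | step 13 | methyl 3-[(1S,2R,4aR,8aR)-1,2,4a,5-tetramethyl-1,2,3,4,4a,7,8,8a-octahydronaphthalen-1-yl]propanoate | COC(=O)CC[C@@]1(C)[C@H](C)CC[C@@]2(C)C(C)=CCC[C@H]12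
F5 | step 13 | 3-[(1S,2R,4aR,8aR)-1,2,4a,5-tetramethyl-1,2,3,4,4a,7,8,8a-octahydronaphthalen-1-yl]propanoic acid | OC(=O)CC[C@@]1(C)[C@H](C)CC[C@@]2(C)C(C)=CCC[C@H]12
F6 | step 13 | 1,3-dioxoisoindolin-2-yl 3-[(1S,2R,4aR,8aR)-1,2,4a,5-tetramethyl-1,2,3,4,4a,7,8,8a-octahydronaphthalen-1-yl]propanoate | O=C(CC[C@@]1(C)[C@H](C)CC[C@@]2(C)C(C)=CCC[C@H]12)ON1C(=O)c2ccccc2C1=O
F7 | step 16 | 2-[(1S,2R,4aR,8aR)-1,2,4a,5-tetramethyl-1,2,3,4,4a,7,8,8a-octahydronaphthalen-1-yl]ethanol | OCC[C@@]1(C)[C@H](C)CC[C@@]2(C)C(C)=CCC[C@H]12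
F8 | step 16 | (1S,2R,4aR,8aR)-1-(2-iodoethyl)-1,2,4a,5-tetramethyl-1,2,3,4,4a,7,8,8a-octahydronaphthalene | ICC[C@@]1(C)[C@H](C)CC[C@@]2(C)C(C)=CCC[C@H]12
F9 | step 16 | {2-[(1S,2R,4aR,8aR)-1,2,4a,5-tetramethyl-1,2,3,4,4a,7,8,8a-octahydronaphthalen-1-yl]ethyl}zinc iodide | I[Zn]CC[C@@]1(C)[C@H](C)CC[C@@]2(C)C(C)=CCC[C@H]12
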